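The target rises slowly in these runs, and its late slope was the first thing I read. The question is how much intermediate A (from here on, A) stands at the end.

the same everywhere: starting material 0.063 M; second reagent 0.126 M

| run | partner | third reagent | temperature | remark | time |
|---|---|---|---|---|---|
| teal | 0.062 M | 0.0662 M | 50 °C | run made earlier |  |
| grey | 0.097 M | 0.0662 M | 72 °C | run made earlier |  |
| amber | 0.0441 M | 0.099 M | 50 °C | run made earlier |  |
| alder | 0.0441 M | 0.0662 M | 80 °C |  | 15 min |
| maple | 0.0441 M | 0.0662 M | 60 °C |  | 15 min |
| elm | 0.0441 M | 0.0662 M | 40 °C |  | 15 min |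

| run | time / min | intermediate A / % | target / % |
|---|---|---|---|
| teal | 4.00 | 51.9 | 0.3 |
| teal | 6.00 | 60.1 | 0.3 |
| teal | 8.00 | 65.0 | 0.1 |
| teal | 12.0 | 70.4 | 0.8 |
| teal | 20.0 | 74.2 | 2.1 |
| teal | 40.0 | 73.6 | 5.3 |
| teal | 50.0 | 71.1 | 7.6 |
| grey | 1.00 | 65.2 | 0.6 |
| grey | 1.33 | 72.0 | 0.2 |
| grey | 2.00 | 78.7 | 0.5 |
| grey | 3.00 | 81.9 | 1.1 |
| grey | 5.00 | 81.3 | 3.2 |
| grey | 8.00 | 76.6 | 6.7 |
| grey | 12.0 | 70.2 | 12.7 |
| amber | 12.0 | 55.6 | 0.7 |
| amber | 20.0 | 59.2 | 1.3 |
| amber | 40.0 | 58.8 | 4.9 |
| amber | 50.0 | 58.8 | 7.0 |

(each reading ± 0.3 percentage points)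
- which flask leads in amount of intermediate A, in percent of the starting material charged ("all alike" within 1.5 percentage points) (alder / maple / elm / all alike)
- how much intermediate A is there at the end, in percent of the starting material charged: alder
- how much intermediate A is there at the end, in percent of the starting material charged: maple
- how much intermediate A is there at the end, in percent of the starting material charged: elm

**Drain time.** Target gained per minute, divided by the A present, gives a pseudo-first-order drain constant k for A. Between 40.0 min and 50.0 min teal gave 0.00318 /min at 50 °C, and between 8.00 min and 12.0 min grey gave 0.0204 /min at 72 °C. I spaced ln k evenly with temperature, going past grey for alder. That gave the drain time τ, the inverse of k, as 24.9 min in alder, 135 min in maple and 733 min in elm.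

**Fill time.** Amber has these flasks' partner charge, and its last reading of A plus target, M = 65.8%, served as my ceiling, with intermediate B unread. Letting A plus target rise as M·t/(t+tf), amber's first reading gave a fill time tf of 2.02 min. Teal and grey, scaled by partner, shortened tf by a factor 4.99 from teal's temperature to grey's. So tf was 0.226 min in alder, 0.975 min in maple and 4.21 min in elm.

**My reckoning.** I took A at 15 min as M·t/(t+tf)·exp(−t/τ). Elm's unfilled share, 21.9%, is larger than its drained share, and alder's unfilled share is smaller than its drained share. I got 35.5% for alder, 55.3% for maple and 50.3% for elm.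

**The result.** The forecast chose maple, with 41.5% for alder, 57.5% for maple and 51.5% for elm, higher than mine in alder; for alder it reckoned that “the drain of about 0.03/min leaves about 41%”, where my drain constant was 0.0402 /min. The flasks gave 39.9% in alder, 58.2% in maple and 51.7% in elm, so maple led.

    second reagent + intermediate A → intermediate B (k = 0.00630 /M/s, Ea = 81.0 kJ/mol)
    third reagent + intermediate B → target (k = 0.0820 /M/s, Ea = 53.0 kJ/mol)
    starting material + second reagent → side product (k = 0.0250 /M/s, Ea = 59.0 kJ/mol)
    starting material + partner → intermediate A (k = 0.430 /M/s, Ea = 53.0 kJ/mol)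
    (constants at 80 °C)

**What ran.** At 15.0 min elm still held 35.7% of its starting material, while alder was down to 1.31% and made A at 0.0505 of the rate it used it. Target plus intermediate B then made up 40.3% of those two and A together in alder, against 45.3% from τ. Alder's charge run at 65 °C, with τ 88.5 min, showed 14.5% against 15.6%, with A at 56.0%.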